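A pitfall with two matching curves is to call the reaction first order in substrate and stop there, when the constant read from them may hide a concentration that both runs shared.

| flask | substrate | acid | remark | time |
|---|---|---|---|---|
| theta | 0.050 M | 0.050 mM | the very flask that is asked about, followed so far |  |
| beta | 0.10 M | 0.050 mM | run made earlier |  |
| flask | 0.050 M | 0.0500 mM |  | 1.0 h |

| run | time / min | substrate / % | target / % |
|---|---|---|---|
| theta | 1.00 | 95.8 | 1.2 |
| theta | 3.00 | 86.5 | 11.3 |
| theta | 5.00 | 79.9 | 18.2 |
| theta | 8.00 | 68.7 | 27.9 |
| theta | 10.0 | 65.1 | 34.6 |
| theta | 15.0 | 52.9 | 49.0 |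
| theta | 20.0 | 39.4 | 57.8 |
| beta | 1.33 | 94.7 | 5.4 |
| beta | 4.00 | 84.5 | 15.2 |
| beta | 6.00 | 76.8 | 22.2 |
| beta | 10.0 | 65.3 | 35.5 |
| beta | 15.0 | 51.8 | 48.9 |
| beta | 20.0 | 40.2 | 58.8 |
| beta | 25.0 | 33.0 | 66.3 |

(readings scatter by 1 percentage point)

- acid is the free proton; pH is minus the decimal logarithm of its molar concentration

- part of the substrate that has reacted at 1.0 h
- pH of the solution at 1.0 h

The beta run holds twice the substrate of the theta run, yet both lose about the same percentage per minute, and both hold 0.050 mM of acid. We therefore begin with the main step: substrate turns into target, acid comes back, and the rate is kH·c(acid)·c(substrate). While c(acid) stays constant, this is pseudo-first-order in substrate. That c(acid) enters to the first power is our assumption, since the two runs do not vary it.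

The last reading of the beta run, 33.0% left at 25.0 min, gives a slope of 0.0443 min⁻¹. Dividing by c(acid) gives the acid constant, the slope per unit of free acid, kH = 887 M⁻¹ min⁻¹. For the asked flask this means 93.0% reacted at 1.0 h.

Next we add a loss of acid, which shows as a sinking slope. The theta run gives 0.0449 min⁻¹ up to 5.00 min and 0.0466 min⁻¹ up to 20.0 min, so our number stands. Last we add anything that holds material back: substrate and target at the last beta reading sum to 99.3%, within the scatter. The beta readings stop at 67.0% reacted, so what we say of the later flask is extrapolation.

The forecast says 93% and pH 4.3, holding that “A constant rate constant implies the free acid is unchanged”; our reckoning gives the same conversion.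

    substrate + acid → weak acid + acid + target (k = 850 M⁻¹ min⁻¹)
    weak acid ⇌ conjugate base + acid, settled at all times (K = 1.30 × 10⁻⁹ M)
    substrate → weak acid + target (k = 6.80 × 10⁻⁴ min⁻¹)
    weak acid → by-product carried off (k = 0.100 min⁻¹)

The flask gives 92.6% reacted and pH 4.30; kH times c(acid) over the hour is 2.66, which leaves 6.99%, and the flask holds 7.4% of substrate. At 0.239 h the step through acid uses substrate 63 times as fast as the step without acid. Taken each by itself, with the other concentrations as charged, the step through acid and the step without acid give substrate half-lives of 0.27 h and 17 h, the first being shorter than the second. Carried to a neighbour flask, like the asked flask but with 2.0 × 10⁻⁵ M of acid, kH gives 65.5% reacted, and that neighbour flask gives 65.9%.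

The numbers in the tables are calculated for substances that don't exist; scatter was added.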